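The numbers in the tables stem from a simulated flask for an exercise; the scatter is artificial.

The product of this flask cannot be pure G: Q stands beside D at the same concentration, and the same L and Z turn it into X.

| flask | D | Q | Z | E | remark | time |
|---|---|---|---|---|---|---|
| Wednesday's | 0.45 M | 0.45 M | 0.90 M | 15 mM | run made earlier |  |
| flask | 0.30 M | 0.30 M | 0.900 M | 15 mM |  | 50 h |

- Wednesday's (time / h: D / %, Q / %): 0.833: 49.0, 49.9; 1.50: 47.2, 49.5; 3.00: 42.6, 48.5; 5.00: 35.3, 46.5; 10.0: 24.6, 43.4

(scatter of a reading: 0.3 percentage points)

- L is single-handed; D and Q are mirror images of each other, charged as a racemate, each of them at the stated concentration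
- reactions considered so far: Z + L + Q -> L + X; Z + L + D -> L + G; L <-> J; E -> L
- an excess is below zero if the other one leads

- part of the D and Q charged together that has reacted at 50 h
- excess of G over X in the product at 50 h
- excess of Q over D among what is left of the two at 50 h

Follow one molecule that reacts. Both steps use L and Z, so these cancel at the fork, and its chance of being D is s[D]/(s[D]+[Q]). Wednesday's run at 10.0 h reads the selectivity factor s, the logarithm of D's charge over D left divided by the same logarithm for Q, as 5.01. One clock θ, D's logarithm, therefore gives both remainders, since Q's logarithm is θ/s.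

From 5.00 h to 10.0 h on Wednesday, after the early climb, mean [Z] is 0.674 M, and θ advances at a reading of 0.107 /M/h times [Z]; E is charged alike in the flask. With [Z] held at its charge, θ reaches 4.82, which ends [Z] at 0.417 M. Averaging 1/[Z] between those two ends gives θ = 3.05, so 4.72% of D and 54.4% of Q remain. This reckoning commits to c 70.5%, eP 35.2%, eS 84.0%.

The weak link is that two-point average. Recomputing [Z] from θ, 0.586 M midway and 0.477 M at the end, Simpson's weights put this θ at 47.6 h, just short of 50 h, which leaves room for the early climb.

The forecast says c 70%, eP 35.5%, eS 83%, on the ground that “D reacts about five times faster than Q”; its eS lies below this reckoning's.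

The flask gives c 70.0%, eP 36.6%, eS 85.5%, and the forecast is right within the tolerance on each.

    Z + L + Q → L + X (k = 1.50 /M²/h)
    Z + L + D → L + G (k = 8.00 /M²/h)
    L ⇌ J (K = 0.410, k = 0.00550 /h)
    E → L (k = 0.640 /h)

In this flask at 8.47 h the half-life of D by its step is 8.3 h against 44 h for Q by its step, a factor of 5.30, and its remainders at 50 h, 4.4% of the charged D and 56% of the charged Q, give s as 5.33. A neighbour flask, charged alike but with 0.0037 M of E, a quarter of this flask's E, keeps 38% of its charged D at 50 h; s = 5.01 turns that into 82.4% of its charged Q, and that neighbour keeps 83%.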